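**Retrosynthetic overview**

- The target comes from its bis-N-tosyl derivative; both indole N–H groups are freed in the last step.
- The strategy rests on C6 of the cyclohexene ring. This CH carries an indol-5-yl group, is allylic to C4=C5 and sits beside the quaternary C1 (methyl, styryl). The C5–C6 bond is therefore cut into two electrophilic carbons, a (Z)-alkenyl bromide (C5) and a benzylic chloride (C6), and is made by nickel-catalysed reductive ring closure.
- The chloride comes from an α-quaternary aldehyde and an indol-5-yl Grignard reagent. C1 is set by deconjugative α-alkylation of the dienolate of an (E)-2-methyl-4-indolylbut-2-enoyl oxazolidinone with a (Z)-bromoalkenyl triflate.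
- Both indole units come from one aryl bromide (5-bromoindole-3-acetic acid: gem-dimethylation, reduction, methylenation). The enoyl unit is built by allylation and cross-metathesis with methacrolein, the bromoalkene by chelation-controlled methylalumination of but-3-yn-1-ol.
- Ring order: the two indole rings are bought with the starting acid; the cyclohexene is the only ring made, in step 17.

Key step: step 17

Abbreviations: Ar = 3-(2-methylbut-3-en-2-yl)-1-tosylindol-5-yl; Ts = 4-methylphenylsulfonyl. Cyclohexene numbering: C1 quaternary (methyl, styryl), C2, C3, C4 (methyl-bearing alkene carbon), C5, C6 (CH–Ar). N-Tosyl replaces N-Boc throughout because it survives the Grignard and hydride steps and still restrains ionisation of the benzylic chloride.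

Assumption: the sodium dienolate of step 12 reacts as a chelated oxazolidinone enolate with the α-methyl cis to O–Na, so the (R)-auxiliary gives the (S) centre; if the other face reacts, the (S)-auxiliary is used, and in step 17 the ligand antipode is taken if the named one is mismatched with C1.

Step 1
Reactants: 1 5-bromoindole-3-acetic acid
Product: 2 methyl 2-(5-bromo-1H-indol-3-yl)acetate
Conditions: MeOH, H2SO4 (cat.), reflux
Reagents that add atoms: methanol, CO
Why: Fischer esterification protects the acid and provides the enolisable ester needed in step 3.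

Step 2
Reactants: 2 methyl 2-(5-bromo-1H-indol-3-yl)acetate
Product: 3 methyl 2-(5-bromo-1-tosylindol-3-yl)acetate
Conditions: NaH (1.1 equiv), THF, 0 °C; TsCl, 0 °C to rt
Reagents that add atoms: 4-methylbenzenesulfonyl chloride, Cc1ccc(S(Cl)(=O)=O)cc1
Why: N-sulfonylation of the indolide (N–H is the most acidic site) installs an electron-withdrawing group that tolerates the later bases, hydrides and Grignard reagent and later restrains the benzylic chloride.

Step 3
Reactants: 3 methyl 2-(5-bromo-1-tosylindol-3-yl)acetate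
Product: 5 methyl 2-(5-bromo-1-tosylindol-3-yl)-2-methylpropanoate, via monomethylated ester 4 (not isolated)
Conditions: NaH (2.5 equiv), MeI (3 equiv), THF/DMF, 0 °C to rt
Reagents that add atoms: iodomethane, CI
Why: Double enolate C-methylation of the arylacetate builds the gem-dimethyl carbon, the N-tosyl group excluding N-methylation.

Step 4
Reactants: 5 methyl 2-(5-bromo-1-tosylindol-3-yl)-2-methylpropanoate
Product: 6 2-(5-bromo-1-tosylindol-3-yl)-2-methylpropanal
Conditions: i-Bu2AlH (1.1 equiv), CH2Cl2, −78 °C; aq. potassium sodium tartrate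
Reagents that add atoms: none
Why: Partial reduction of the hindered ester stops at the aldehyde because the tetrahedral aluminium alkoxide is stable at −78 °C and collapses only on work-up.

Step 5
Reactants: 6 2-(5-bromo-1-tosylindol-3-yl)-2-methylpropanal
Product: 7 5-bromo-3-(2-methylbut-3-en-2-yl)-1-tosylindole
Conditions: Ph3PCH3Br, KOtBu, THF, 0 °C to rt
Reagents that add atoms: methyltriphenylphosphonium bromide, C[P+](c1ccccc1)(c1ccccc1)c1ccccc1.[Br-]
Why: Wittig methylenation of the non-enolisable aldehyde completes the 1,1-dimethylallyl group.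

Step 6
Reactants: 8 but-3-yn-1-ol
Product: 11 (Z)-4-bromo-3-methylbut-3-en-1-ol, via (E)-alkenylalane 9 (not isolated), via cyclic (Z)-alkenylalane 10 (not isolated)
Conditions: AlMe3 (3 equiv), Cp2ZrCl2 (0.25 equiv), ClCH2CH2Cl, rt then 80 °C; NBS, THF, −30 to 0 °C; aq. work-up
Reagents that add atoms: trimethylaluminium, C[Al](C)C; N-bromosuccinimide, O=C1CCC(=O)N1Br
Why: Zirconium-catalysed syn-methylalumination gives the (E)-alkenylalane, heating lets the aluminium alkoxide chelate isomerise it to the (Z)-oxaaluminacycle, and bromodealumination with retention places Br cis to the hydroxyethyl chain.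

Step 7
Reactants: 11 (Z)-4-bromo-3-methylbut-3-en-1-ol
Product: 12 (Z)-4-bromo-3-methylbut-3-en-1-yl trifluoromethanesulfonate
Conditions: Tf2O, 2,6-lutidine, CH2Cl2, −78 °C; cold work-up, used at once
Reagents that add atoms: trifluoromethanesulfonic anhydride, O=S(=O)(OS(=O)(=O)C(F)(F)F)C(F)(F)F
Why: O-sulfonylation of the primary alcohol with a hindered base gives the alkyl triflate, an electrophile reactive enough at low temperature for the hindered dienolate of step 12.

Step 8
Reactants: 7 5-bromo-3-(2-methylbut-3-en-2-yl)-1-tosylindole; 13 2-allyl-4,4,5,5-tetramethyl-1,3,2-dioxaborolane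
Product: 14 5-allyl-3-(2-methylbut-3-en-2-yl)-1-tosylindole
Conditions: Pd(dppf)Cl2 (5 mol%), CsF, THF, 65 °C
Reagents that add atoms: none
Why: Suzuki–Miyaura allylation, in which fluoride-promoted allyl transfer to the arylpalladium bromide is faster than Heck insertion into the hindered 1,1-dimethylallyl alkene.

Step 9
Reactants: 14 5-allyl-3-(2-methylbut-3-en-2-yl)-1-tosylindole; 15 methacrolein
Product: 16 (E)-2-methyl-4-Ar-but-2-enal
Conditions: second-generation Grubbs catalyst (5 mol%), methacrolein (3 equiv), CH2Cl2, 40 °C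
Reagents that add atoms: none
Why: Olefin cross-metathesis of the terminal allyl group with methacrolein gives the trisubstituted (E)-enal under thermodynamic control, the 1,1-dimethylallyl vinyl group beside a quaternary carbon being too hindered to take part.

Step 10
Reactants: 16 (E)-2-methyl-4-Ar-but-2-enal
Product: 17 (E)-2-methyl-4-Ar-but-2-enoic acid
Conditions: NaClO2, NaH2PO4, 2-methylbut-2-ene, t-BuOH/H2O, rt
Reagents that add atoms: sodium chlorite, [Na+].[O-]Cl=O
Why: Pinnick oxidation gives the acid under buffered, non-basic conditions, so the double bond stays conjugated to the carbonyl and the scavenger protects the other alkenes from hypochlorous acid.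

Step 11
Reactants: 17 (E)-2-methyl-4-Ar-but-2-enoic acid; 18 (R)-4-benzyloxazolidin-2-one
Product: 20 (R)-4-benzyl-3-[(E)-2-methyl-4-Ar-but-2-enoyl]oxazolidin-2-one, via mixed pivalic anhydride 19 (not isolated)
Conditions: PivCl, Et3N, THF, −20 °C; then LiCl, 18, rt
Reagents that add atoms: none
Why: Mixed-anhydride N-acylation of the oxazolidinone under LiCl/Et3N needs no strong base, so the (E)-2-methyl-2-enoyl unit is carried over without deconjugation.

Step 12
Reactants: 20 (R)-4-benzyl-3-[(E)-2-methyl-4-Ar-but-2-enoyl]oxazolidin-2-one; 12 (Z)-4-bromo-3-methylbut-3-en-1-yl trifluoromethanesulfonate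
Product: 22 (R)-4-benzyl-3-[(2S,3E)-2-[(Z)-4-bromo-3-methylbut-3-enyl]-2-methyl-4-Ar-but-3-enoyl]oxazolidin-2-one, via sodium dienolate 21 (not isolated)
Conditions: NaN(SiMe3)2 (1.1 equiv), THF, −78 °C; then 12 (1.5 equiv), −78 to −40 °C
Reagents that add atoms: none
Why: Deconjugative α-alkylation of an enoyl-oxazolidinone dienolate (Evans alkylation): γ-deprotonation of the s-trans (E)-2-methyl-2-enoyl imide should give the chelated sodium dienolate with methyl cis to O–Na, the triflate attacks Cα on the face away from the benzyl group, and this sets the quaternary C1 as S while forming the (E)-styryl double bond.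

Step 13
Reactants: 22 (R)-4-benzyl-3-[(2S,3E)-2-[(Z)-4-bromo-3-methylbut-3-enyl]-2-methyl-4-Ar-but-3-enoyl]oxazolidin-2-one
Product: 23 (2S,3E)-2-[(Z)-4-bromo-3-methylbut-3-enyl]-2-methyl-4-Ar-but-3-en-1-ol
Conditions: LiBH4, MeOH (1 equiv), THF, 0 °C
Reagents that add atoms: none
Why: Reductive cleavage of the N-acyl oxazolidinone by hydride attack at the exocyclic carbonyl frees the neopentyl alcohol and the recoverable auxiliary, and borohydride leaves the alkenyl bromide and the sulfonamides alone.

Step 14
Reactants: 23 (2S,3E)-2-[(Z)-4-bromo-3-methylbut-3-enyl]-2-methyl-4-Ar-but-3-en-1-ol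
Product: 24 (2S,3E)-2-[(Z)-4-bromo-3-methylbut-3-enyl]-2-methyl-4-Ar-but-3-enal
Conditions: Dess–Martin periodinane, CH2Cl2, 0 °C to rt
Reagents that add atoms: none
Why: Dess–Martin oxidation gives an aldehyde with no α-hydrogen, which cannot enolise or epimerise.

Step 15
Reactants: 24 (2S,3E)-2-[(Z)-4-bromo-3-methylbut-3-enyl]-2-methyl-4-Ar-but-3-enal; 7 5-bromo-3-(2-methylbut-3-en-2-yl)-1-tosylindole
Product: 26 (2S,3E)-2-[(Z)-4-bromo-3-methylbut-3-enyl]-2-methyl-1,4-di-Ar-but-3-en-1-ol (both carbinol epimers), via arylmagnesium bromide 25 (not isolated)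
Conditions: 7, Mg, LiCl, THF, rt, solution decanted from Mg; then 24, THF, 0 °C to rt; H2O
Reagents that add atoms: none
Why: Grignard 1,2-addition to the non-enolisable aldehyde, in which the N-sulfonyl groups and the alkenyl bromide are inert to ArMgBr and the uncontrolled carbinol centre does not matter because step 17 erases it.

Step 16
Reactants: 26 (2S,3E)-2-[(Z)-4-bromo-3-methylbut-3-enyl]-2-methyl-1,4-di-Ar-but-3-en-1-ol
Product: 27 benzylic chloride, (2S,3E)-1-chloro-2-[(Z)-4-bromo-3-methylbut-3-enyl]-2-methyl-1,4-di-Ar-but-3-ene (either C6 epimer)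
Conditions: PPh3, NCS, CH2Cl2, 0 to 40 °C
Reagents that add atoms: N-chlorosuccinimide, O=C1CCC(=O)N1Cl
Why: Appel-type chlorination through the alkoxyphosphonium chloride ion pair replaces OH by Cl without free acid, the N-tosyl groups holding back ionisation at C6.

Step 17
Reactants: 27 benzylic chloride (either C6 epimer)
Product: 28 bis-N-tosyl cyclohexene, (1S,6R)-1,4-dimethyl-1-[(E)-2-Ar-vinyl]-6-Ar-cyclohex-4-ene in the numbering above (Ar at C6 cis to the C1 methyl, trans to the styryl)
Conditions: NiCl2(dme) (10 mol%), (3aR,3a'R,8aS,8a'S)-2,2'-(cyclopropane-1,1-diyl)bis(3a,8a-dihydro-8H-indeno[1,2-d]oxazole) (12 mol%), Mn powder (3 equiv), NaI (0.5 equiv), DMA, 0 °C to rt, 0.02 M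
Reagents that add atoms: none
Why: Proposed new method: zerovalent nickel inserts into the (Z)-alkenyl C–Br bond with retention, a monovalent nickel halide abstracts chlorine from C6 to give a benzylic radical, the alkenylnickel centre captures this radical, and C5–C6 reductive elimination from trivalent nickel releases 28 while manganese returns nickel to the zerovalent state. The closest known reaction type is the intermolecular nickel-catalysed enantioselective reductive coupling of alkenyl bromides with secondary benzylic chlorides under these NiCl2(dme)/bis(oxazoline)/Mn/NaI conditions; the ring-closing form beside a quaternary carbon is without precedent. The cyclohexene closes by intramolecular radical capture and reductive elimination through a seven-membered nickelacycle, which only the Z bromide can reach. The new C6 stereocentre is set at capture and reductive elimination by the bis(oxazoline) ligand acting together with the fixed C1 centre, and because the radical erases the chloride configuration both epimers of 27 converge. The step needs cross-selectivity (alkenyl bromide to nickel, benzylic chloride to radical) and ring closure in preference to oligomerisation or 1,2-styryl shift of the radical; the different activation modes of the two halides, the N-tosyl groups that keep the chloride from ionising, the greater stability of the benzylic radical and high dilution should secure these.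

Step 18
Reactants: 28 bis-N-tosyl cyclohexene
Product: 29 EANPDB:ANNO_00013
Conditions: Cs2CO3, MeOH/THF (1:2), 65 °C
Reagents that add atoms: none
Why: Methanolysis of both indole N-sulfonyl groups (methoxide attack at sulfur) under carbonate base frees the two N–H indoles without touching the alkenes or the two stereocentres.

**Compound list**

1 | 5-bromoindole-3-acetic acid | OC(=O)Cc1c[nH]c2ccc(Br)cc12 | starting material
2 | methyl 2-(5-bromo-1H-indol-3-yl)acetate | COC(=O)Cc1c[nH]c2ccc(Br)cc12 | intermediate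
3 | methyl 2-(5-bromo-1-tosylindol-3-yl)acetate | COC(=O)Cc1cn(S(=O)(=O)c2ccc(C)cc2)c2ccc(Br)cc12 | intermediate
4 | methyl 2-(5-bromo-1-tosylindol-3-yl)propanoate (racemic, not isolated) | COC(=O)C(C)c1cn(S(=O)(=O)c2ccc(C)cc2)c2ccc(Br)cc12 | intermediate
5 | methyl 2-(5-bromo-1-tosylindol-3-yl)-2-methylpropanoate | COC(=O)C(C)(C)c1cn(S(=O)(=O)c2ccc(C)cc2)c2ccc(Br)cc12 | intermediate
6 | 2-(5-bromo-1-tosylindol-3-yl)-2-methylpropanal | O=CC(C)(C)c1cn(S(=O)(=O)c2ccc(C)cc2)c2ccc(Br)cc12 | intermediate
7 | 5-bromo-3-(2-methylbut-3-en-2-yl)-1-tosylindole | C=CC(C)(C)c1cn(S(=O)(=O)c2ccc(C)cc2)c2ccc(Br)cc12 | intermediate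
8 | but-3-yn-1-ol | C#CCCO | starting material
9 | (E)-alkenylalane, dimethylaluminium alkoxide of (E)-4-(dimethylalumanyl)-3-methylbut-3-en-1-ol (not isolated) | C/C(CCO[Al](C)C)=C\[Al](C)C | intermediate
10 | cyclic (Z)-alkenylalane, six-membered oxaaluminacycle (not isolated) | CC1=C[Al](C)OCC1 | intermediate
11 | (Z)-4-bromo-3-methylbut-3-en-1-ol | OCC/C(C)=C\Br | intermediate
12 | (Z)-4-bromo-3-methylbut-3-en-1-yl trifluoromethanesulfonate | O=S(=O)(OCC/C(C)=C\Br)C(F)(F)F | intermediate
13 | 2-allyl-4,4,5,5-tetramethyl-1,3,2-dioxaborolane | C=CCB1OC(C)(C)C(C)(C)O1 | starting material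
14 | 5-allyl-3-(2-methylbut-3-en-2-yl)-1-tosylindole | C=CC(C)(C)c1cn(S(=O)(=O)c2ccc(C)cc2)c2ccc(CC=C)cc12 | intermediate
15 | methacrolein | C=C(C)C=O | starting material
16 | (E)-2-methyl-4-Ar-but-2-enal | C=CC(C)(C)c1cn(S(=O)(=O)c2ccc(C)cc2)c2ccc(C/C=C(\C)C=O)cc12 | intermediate
17 | (E)-2-methyl-4-Ar-but-2-enoic acid | C=CC(C)(C)c1cn(S(=O)(=O)c2ccc(C)cc2)c2ccc(C/C=C(\C)C(=O)O)cc12 | intermediate
18 | (R)-4-benzyloxazolidin-2-one | O=C1N[C@H](Cc2ccccc2)CO1 | starting material
19 | mixed pivalic anhydride of 17 (not isolated) | C=CC(C)(C)c1cn(S(=O)(=O)c2ccc(C)cc2)c2ccc(C/C=C(\C)C(=O)OC(=O)C(C)(C)C)cc12 | intermediate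
20 | (R)-4-benzyl-3-[(E)-2-methyl-4-Ar-but-2-enoyl]oxazolidin-2-one | C=CC(C)(C)c1cn(S(=O)(=O)c2ccc(C)cc2)c2ccc(C/C=C(\C)C(=O)N3[C@H](Cc4ccccc4)COC3=O)cc12 | intermediate
21 | sodium dienolate of 20, methyl cis to O–Na, (E)-styryl (not isolated) | C=CC(C)(C)c1cn(S(=O)(=O)c2ccc(C)cc2)c2ccc(/C=C/C(C)=C(/[O-])N3[C@H](Cc4ccccc4)COC3=O)cc12.[Na+] | intermediate
22 | (R)-4-benzyl-3-[(2S,3E)-2-[(Z)-4-bromo-3-methylbut-3-enyl]-2-methyl-4-Ar-but-3-enoyl]oxazolidin-2-one | C=CC(C)(C)c1cn(S(=O)(=O)c2ccc(C)cc2)c2ccc(/C=C/[C@](C(=O)N3[C@H](Cc4ccccc4)COC3=O)(C)CC/C(C)=C\Br)cc12 | intermediate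
23 | (2S,3E)-2-[(Z)-4-bromo-3-methylbut-3-enyl]-2-methyl-4-Ar-but-3-en-1-ol | C=CC(C)(C)c1cn(S(=O)(=O)c2ccc(C)cc2)c2ccc(/C=C/[C@](CO)(C)CC/C(C)=C\Br)cc12 | intermediate
24 | (2S,3E)-2-[(Z)-4-bromo-3-methylbut-3-enyl]-2-methyl-4-Ar-but-3-enal | C=CC(C)(C)c1cn(S(=O)(=O)c2ccc(C)cc2)c2ccc(/C=C/[C@](C=O)(C)CC/C(C)=C\Br)cc12 | intermediate
25 | [3-(2-methylbut-3-en-2-yl)-1-tosylindol-5-yl]magnesium bromide (not isolated) | C=CC(C)(C)c1cn(S(=O)(=O)c2ccc(C)cc2)c2ccc([Mg]Br)cc12 | intermediate
26 | (2S,3E)-2-[(Z)-4-bromo-3-methylbut-3-enyl]-2-methyl-1,4-di-Ar-but-3-en-1-ol, carbinol epimers | C=CC(C)(C)c1cn(S(=O)(=O)c2ccc(C)cc2)c2ccc(/C=C/[C@](C(O)c3ccc4c(c3)c(C(C)(C)C=C)cn4S(=O)(=O)c3ccc(C)cc3)(C)CC/C(C)=C\Br)cc12 | intermediate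
27 | benzylic chloride, key-step precursor (bis-N-tosyl, either C6 epimer) | C=CC(C)(C)c1cn(S(=O)(=O)c2ccc(C)cc2)c2ccc(/C=C/[C@](C(Cl)c3ccc4c(c3)c(C(C)(C)C=C)cn4S(=O)(=O)c3ccc(C)cc3)(C)CC/C(C)=C\Br)cc12 | intermediate
28 | bis-N-tosyl derivative of the target, C1 S and C6 R in the numbering above | C=CC(C)(C)c1cn(S(=O)(=O)c2ccc(C)cc2)c2ccc(/C=C/[C@]3(C)CCC(C)=C[C@H]3c3ccc4c(c3)c(C(C)(C)C=C)cn4S(=O)(=O)c3ccc(C)cc3)cc12 | intermediate
29 | EANPDB:ANNO_00013 | C=CC(C)(C)c1c[nH]c2ccc(/C=C/[C@]3(C)CCC(C)=C[C@H]3c3ccc4[nH]cc(C(C)(C)C=C)c4c3)cc12 | target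

**Step count and risks**

Total step count: 18. Longest linear sequence: 16 steps (steps 1 to 5 and 8 to 18).

Steps most likely to fail:

1. Step 17 (key ring closure). The benzylic radical may escape capture at nickel (hydrogen abstraction, 1,2-styryl shift through a cyclopropylcarbinyl radical), coupling may occur between molecules, or the face of C6 may be poorly controlled beside the quaternary carbon. Fallback by known chemistry, setting out from bromide 7 and returning at 28:
   - A Heck reaction of 7 with 2-methylbut-3-en-2-ol (Pd(OAc)2, P(o-tol)3, Et3N, DMF, 100 °C) should give the (E)-tertiary allylic alcohol F1.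
   - Acid-catalysed dehydration (p-TsOH, toluene, 80 °C) should give the (E)-1-aryl-3-methylbuta-1,3-diene F2.
   - Heating F2 (toluene, 130 °C, BHT) should give its Diels–Alder dimer, in which the isopropenyl double bond of one molecule is the dienophile and the ortho/para orientation is favoured.
   - The racemic trans dimer F3 would be separated from the cis isomer and resolved by preparative HPLC on a chiral stationary phase; the enantiomer identical with 28 re-enters the route.

2. Step 12 (quaternary centre). The triflate may be lost by elimination, the dienolate may react at oxygen or at the γ-carbon, or facial selectivity may be poor. Fallback, setting out from acid 17 and returning at 23: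
   - Esterification of 17 (MeI, K2CO3, DMF) gives the methyl ester F4.
   - Alcohol 11 is converted (I2, PPh3, imidazole) into the iodide F5.
   - The lithium dienolate of F4 (LiN(SiMe3)2, THF/DMPU, −78 °C), more nucleophilic than the imide dienolate, is α-alkylated with F5 to give the racemic quaternary ester F6.
   - Reduction with i-Bu2AlH gives the racemic alcohol F7, which is resolved by preparative chromatography on a chiral phase to give 23.

3. Step 16 (chlorination). Ionisation at C6 may be followed by participation of the neighbouring styryl group (homoallyl–cyclopropylcarbinyl rearrangement) or by elimination. Fallback, setting out from alcohol 26 and returning at 28: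
   - 26 is acylated with methyl chlorooxoacetate (pyridine, DMAP, CH2Cl2, 0 °C) to the mixed methyl oxalate F8; this does not break the C6–O bond.
   - F8 then serves as the benzylic radical precursor in the nickel/manganese ring closure (reductive C–O activation of a benzylic oxalate).

Further compounds
F1 | step 17 | (E)-2-methyl-4-Ar-but-3-en-2-ol | C=CC(C)(C)c1cn(S(=O)(=O)c2ccc(C)cc2)c2ccc(/C=C/C(C)(C)O)cc12
F2 | step 17 | 5-[(E)-3-methylbuta-1,3-dienyl]-3-(2-methylbut-3-en-2-yl)-1-tosylindole | C=CC(C)(C)c1cn(S(=O)(=O)c2ccc(C)cc2)c2ccc(/C=C/C(C)=C)cc12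
F3 | step 17 | racemic trans Diels–Alder dimer (racemate of 28) | C=CC(C)(C)c1cn(S(=O)(=O)c2ccc(C)cc2)c2ccc(/C=C/C3(C)CCC(C)=CC3c3ccc4c(c3)c(C(C)(C)C=C)cn4S(=O)(=O)c3ccc(C)cc3)cc12
F4 | step 12 | methyl (E)-2-methyl-4-Ar-but-2-enoate | C=CC(C)(C)c1cn(S(=O)(=O)c2ccc(C)cc2)c2ccc(C/C=C(\C)C(=O)OC)cc12
F5 | step 12 | (Z)-1-bromo-4-iodo-2-methylbut-1-ene | ICC/C(C)=C\Br
F6 | step 12 | racemic methyl (E)-2-[(Z)-4-bromo-3-methylbut-3-enyl]-2-methyl-4-Ar-but-3-enoate | C=CC(C)(C)c1cn(S(=O)(=O)c2ccc(C)cc2)c2ccc(/C=C/C(C)(CC/C(C)=C\Br)C(=O)OC)cc12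
F7 | step 12 | racemic (E)-2-[(Z)-4-bromo-3-methylbut-3-enyl]-2-methyl-4-Ar-but-3-en-1-ol (racemate of 23) | C=CC(C)(C)c1cn(S(=O)(=O)c2ccc(C)cc2)c2ccc(/C=C/C(C)(CO)CC/C(C)=C\Br)cc12
F8 | step 16 | methyl oxalate ester of 26 | C=CC(C)(C)c1cn(S(=O)(=O)c2ccc(C)cc2)c2ccc(/C=C/[C@](C(OC(=O)C(=O)OC)c3ccc4c(c3)c(C(C)(C)C=C)cn4S(=O)(=O)c3ccc(C)cc3)(C)CC/C(C)=C\Br)cc12
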